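The benzene ring is cut at C4–C5 and C1–C2. Its alternating pattern (OH on C1 and C3, chain on C5, H on C2, C4 and C6) is that of two three-carbon units. C5–C6–C1 comes from an alk-2-ynoate whose alkyne terminus bears the chain, and C2–C3–C4 comes from dimethyl 3-oxopentanedioate. One anionic Michael–Dieckmann operation joins them and yields the arene directly, the alkyne supplying the unsaturation. The precursor is a C20 methyl ynoate made from methyl ricinoleate, whose carboxyl carbon becomes C5. It already holds the Z alkene and the carbinol centre, inverted to S and masked as a TBS ether. The two extra esters leave as CO2.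

Key step: step 6

Remark: ring atoms are numbered as in benzene-1,3-diol and chain atoms C1'–C17' from the ring. Natural methyl ricinoleate is 12R, and the CIP order at the carbinol carbon (O > allylic CH2 > hexyl CH2 > H) holds in every compound, so the 11'S target needs exactly one inversion, placed in step 1 (TBS = tert-butyldimethylsilyl).

Step 1
Reactants: 1 methyl ricinoleate, methyl (9Z,12R)-12-hydroxyoctadec-9-enoate; 2 4-nitrobenzoic acid
Product: 3 methyl (9Z,12S)-12-(4-nitrobenzoyloxy)octadec-9-enoate
Conditions: PPh3, DIAD, THF, 0 °C to rt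
Reagents that add atoms: 4-nitrobenzoic acid (2), O=C(O)c1ccc(cc1)[N+](=O)[O-]
Why: Mitsunobu reaction: the alkoxyphosphonium ion of the unhindered secondary alcohol is displaced by 4-nitrobenzoate in an SN2 event that inverts C12 from R to S, and the low pKa of this acid keeps carboxylate attack ahead of E2 loss toward the conjugated diene.

Step 2
Reactants: 3 methyl (9Z,12S)-12-(4-nitrobenzoyloxy)octadec-9-enoate
Product: 4 methyl (9Z,12S)-12-hydroxyoctadec-9-enoate
Conditions: K2CO3 (cat.), MeOH, rt
Reagents that add atoms: none
Why: Base-catalysed transesterification cleaves the electron-poor benzoate at its acyl–oxygen bond, so the C12–O bond and the S configuration set in step 1 are untouched, while exchange at the C1 methyl ester is degenerate in methanol.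

Step 3
Reactants: 4 methyl (9Z,12S)-12-hydroxyoctadec-9-enoate; 5 tert-butyldimethylsilyl chloride
Product: 6 methyl (9Z,12S)-12-(tert-butyldimethylsilyloxy)octadec-9-enoate
Conditions: imidazole, DMF, rt
Reagents that add atoms: tert-butyldimethylsilyl chloride (5), CC(C)(C)[Si](C)(C)Cl
Why: Imidazole-promoted silyl ether protection forms only an O–Si bond at the single hydroxyl group, and a secondary TBS ether is chosen because it withstands hydride, organolithium, alkoxide and hot hydroxide yet falls to mild acid at the end.

Step 4
Reactants: 6 methyl (9Z,12S)-12-(tert-butyldimethylsilyloxy)octadec-9-enoate; 7 dimethyl (1-diazo-2-oxopropyl)phosphonate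
Product: 9 (10Z,13S)-13-(tert-butyldimethylsilyloxy)nonadec-10-en-1-yne, via silyloxy aldehyde 8 (not isolated)
Conditions: i-Bu2AlH (1.1 equiv), CH2Cl2, −78 °C; MeOH, −78 to 0 °C; 7, K2CO3, 0 °C to rt; aq. potassium sodium tartrate
Reagents that add atoms: dimethyl (1-diazo-2-oxopropyl)phosphonate (7), COP(=O)(OC)C(=[N+]=[N-])C(C)=O
Why: Partial ester reduction followed in the same flask by Ohira–Bestmann homologation: the aluminium hemiacetal persists at −78 °C and releases 8 only on the methanol quench, where the diazomethylphosphonate anion made from 7 turns the CHO carbon into the internal alkyne carbon by olefination, N2 loss and 1,2-hydride shift, with no stereocentre or alkene within reach.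

Step 5
Reactants: 9 (10Z,13S)-13-(tert-butyldimethylsilyloxy)nonadec-10-en-1-yne; 10 methyl chloroformate
Product: 12 methyl (11Z,14S)-14-(tert-butyldimethylsilyloxy)icos-11-en-2-ynoate, via lithium acetylide 11 (not isolated)
Conditions: n-BuLi (1.05 equiv), THF, −78 °C; 10, −78 to 0 °C
Reagents that add atoms: methyl chloroformate (10), COC(=O)Cl
Why: Deprotonation of the terminal alkyne and C-acylation of the acetylide with a chloroformate is the standard alkynoate synthesis, and the plain methyl ester is kept on purpose so that every ester and the alkoxide released in step 6 are the same and acyl transfer there stays reversible.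

Step 6
Reactants: 12 methyl (11Z,14S)-14-(tert-butyldimethylsilyloxy)icos-11-en-2-ynoate; 13 dimethyl 3-oxopentanedioate
Product: 16 dimethyl 2,4-dihydroxy-6-[(8Z,11S)-11-(tert-butyldimethylsilyloxy)heptadec-8-enyl]benzene-1,3-dicarboxylate, via sodium enolate 14 (not isolated), via Michael adduct 15 (not isolated)
Conditions: 13 (1.3 equiv), NaH (2.6 equiv), THF, 0 °C; 12, 0 to 60 °C; cold 1 M HCl to pH 3
Reagents that add atoms: dimethyl 3-oxopentanedioate (13), COC(=O)CC(=O)CC(=O)OC
Why: This is a Michael–Dieckmann benzannulation, the established reaction of acetonedicarboxylate anions with acetylenic carbonyl compounds that gives phenols and resorcinols. Enolate 14 attacks the electrophilic alkyne carbon C3 of 12 (future ring C5, new bond C4–C5) to give 15, which is deprotonated at once at its triply activated C–H, so that the enoate geometry equilibrates through the delocalised anion and the ester can come cis to the ketodiester arm. The second equivalent of NaH ionises the remaining CH2 between ketone and ester, and this carbon attacks the enoate ester carbonyl in a 6-exo-trig acyl substitution (new bond C1–C2) with loss of methoxide, after which two keto–enol shifts give the benzene ring without any oxidant, since the alkyne brought in the missing unsaturation. No stereocentre is created, and C11' and the Z alkene are remote from the reacting atoms in a medium that attacks neither a secondary TBS ether nor an isolated alkene. The selectivity needed is acylation on carbon and not on the enolate oxygen: it is secured by the full second equivalent of base (the last-formed carbanion is the most nucleophilic site and free methoxide stays available), by having methyl esters and methoxide throughout so that any O-acylation is reversible, and by the irreversible removal of 16 as its disodium phenoxide. A base-induced shift of 12 to the allenoate does no harm, because that isomer accepts the nucleophile at the same carbon.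

Step 7
Reactants: 16 dimethyl 2,4-dihydroxy-6-[(8Z,11S)-11-(tert-butyldimethylsilyloxy)heptadec-8-enyl]benzene-1,3-dicarboxylate
Product: 18 5-[(8Z,11S)-11-(tert-butyldimethylsilyloxy)heptadec-8-enyl]benzene-1,3-diol, via dihydroxyisophthalic acid 17 (not isolated)
Conditions: KOH (excess), H2O–1,4-dioxane, 100 °C, Ar; 1 M HCl, 0 °C, pH 3, extraction; crude 17, DMF, 130 °C
Reagents that add atoms: none
Why: Saponification followed by thermal protodecarboxylation: hot hydroxide cleaves both flanked esters, and each carboxyl group of 17 has hydroxyl groups ortho/para or ortho/ortho to it, so ipso protonation and CO2 loss occur on moderate heating, far below the alkali-fission temperatures of ricinoleates and without effect on the Z alkene or C11' (any silyl ether lost early only anticipates step 8).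

Step 8
Reactants: 18 5-[(8Z,11S)-11-(tert-butyldimethylsilyloxy)heptadec-8-enyl]benzene-1,3-diol
Product: 19 5-[(8Z,11S)-11-hydroxyheptadec-8-enyl]benzene-1,3-diol
Conditions: HCl (1.25 M in MeOH), rt
Reagents that add atoms: none
Why: Acid-catalysed methanolysis of the secondary silyl ether breaks only the O–Si bond, so the S configuration is retained, and neither the resorcinol nor the homoallylic Z alkene reacts with dilute methanolic HCl at room temperature.

Compound list
1 | methyl ricinoleate, methyl (9Z,12R)-12-hydroxyoctadec-9-enoate | CCCCCC[C@@H](O)C/C=C\CCCCCCCC(=O)OC | starting material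
2 | 4-nitrobenzoic acid | O=C(O)c1ccc(cc1)[N+](=O)[O-] | starting material
3 | methyl (9Z,12S)-12-(4-nitrobenzoyloxy)octadec-9-enoate | CCCCCC[C@H](OC(=O)c1ccc(cc1)[N+](=O)[O-])C/C=C\CCCCCCCC(=O)OC | intermediate
4 | methyl (9Z,12S)-12-hydroxyoctadec-9-enoate | CCCCCC[C@H](O)C/C=C\CCCCCCCC(=O)OC | intermediate
5 | tert-butyldimethylsilyl chloride | CC(C)(C)[Si](C)(C)Cl | starting material
6 | methyl (9Z,12S)-12-(tert-butyldimethylsilyloxy)octadec-9-enoate | CCCCCC[C@H](O[Si](C)(C)C(C)(C)C)C/C=C\CCCCCCCC(=O)OC | intermediate
7 | dimethyl (1-diazo-2-oxopropyl)phosphonate | COP(=O)(OC)C(=[N+]=[N-])C(C)=O | starting material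
8 | (9Z,12S)-12-(tert-butyldimethylsilyloxy)octadec-9-enal | CCCCCC[C@H](O[Si](C)(C)C(C)(C)C)C/C=C\CCCCCCCC=O | intermediate
9 | (10Z,13S)-13-(tert-butyldimethylsilyloxy)nonadec-10-en-1-yne | CCCCCC[C@H](O[Si](C)(C)C(C)(C)C)C/C=C\CCCCCCCC#C | intermediate
10 | methyl chloroformate | COC(=O)Cl | starting material
11 | lithium acetylide of 9, [(10Z,13S)-13-(tert-butyldimethylsilyloxy)nonadec-10-en-1-ynyl]lithium | CCCCCC[C@H](O[Si](C)(C)C(C)(C)C)C/C=C\CCCCCCCC#C[Li] | intermediate
12 | methyl (11Z,14S)-14-(tert-butyldimethylsilyloxy)icos-11-en-2-ynoate | CCCCCC[C@H](O[Si](C)(C)C(C)(C)C)C/C=C\CCCCCCCC#CC(=O)OC | intermediate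
13 | dimethyl 3-oxopentanedioate | COC(=O)CC(=O)CC(=O)OC | starting material
14 | sodium (Z)-enolate of dimethyl 3-oxopentanedioate | [Na+].COC(=O)/C=C(\[O-])CC(=O)OC | intermediate
15 | trimethyl (1Z)-2-[(8Z,11S)-11-(tert-butyldimethylsilyloxy)heptadec-8-enyl]-4-oxopent-1-ene-1,3,5-tricarboxylate (reactive geometry, drawn neutral, C3 labile) | CCCCCC[C@H](O[Si](C)(C)C(C)(C)C)C/C=C\CCCCCCC/C(=C/C(=O)OC)C(C(=O)OC)C(=O)CC(=O)OC | intermediate
16 | dimethyl 2,4-dihydroxy-6-[(8Z,11S)-11-(tert-butyldimethylsilyloxy)heptadec-8-enyl]benzene-1,3-dicarboxylate | CCCCCC[C@H](O[Si](C)(C)C(C)(C)C)C/C=C\CCCCCCCc1cc(O)c(C(=O)OC)c(O)c1C(=O)OC | intermediate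
17 | 2,4-dihydroxy-6-[(8Z,11S)-11-(tert-butyldimethylsilyloxy)heptadec-8-enyl]benzene-1,3-dicarboxylic acid | CCCCCC[C@H](O[Si](C)(C)C(C)(C)C)C/C=C\CCCCCCCc1cc(O)c(C(=O)O)c(O)c1C(=O)O | intermediate
18 | 5-[(8Z,11S)-11-(tert-butyldimethylsilyloxy)heptadec-8-enyl]benzene-1,3-diol | CCCCCC[C@H](O[Si](C)(C)C(C)(C)C)C/C=C\CCCCCCCc1cc(O)cc(O)c1 | intermediate
19 | 5-[(8Z,11S)-11-hydroxyheptadec-8-enyl]benzene-1,3-diol | CCCCCC[C@H](O)C/C=C\CCCCCCCc1cc(O)cc(O)c1 | target

Total step count: 8. Longest linear sequence: 8 steps (1 to 19).

Steps most likely to fail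

Step 6. Three processes may go wrong:
- Ring closure through the enolate oxygen could outrun closure through carbon and not be corrected by equilibration.
- The ketodiester could self-condense.
- The base could oligomerise the ynoate.

Closure through the other carbon terminus of the delocalised anion onto the distal ester would be harmless, because both ester groups are lost in step 7 and the same 18 results.

The fallback sets out from 12 and comes back at 18. It replaces the anionic [3+3] union by a thermal [4+2] one. Compound 12 would be heated (xylene, 140 °C, sealed vessel) with purchased 1-methoxy-1,3-bis(trimethylsilyloxy)buta-1,3-diene (COC(O[Si](C)(C)C)=CC(=C)O[Si](C)(C)C). This is a Diels–Alder reaction, a known way from alk-2-ynoates to resorcylates. The nucleophilic CH2 terminus of the diene bonds to C3 of 12. This should give methyl 2-[(8Z,11S)-11-(tert-butyldimethylsilyloxy)heptadec-8-enyl]-6-methoxy-4,6-bis(trimethylsilyloxy)cyclohexa-1,4-diene-1-carboxylate F1. With 0.1 M aq. HCl in THF at 0 °C this loses methanol and both trimethylsilyl groups and aromatises to methyl 2,4-dihydroxy-6-[(8Z,11S)-11-(tert-butyldimethylsilyloxy)heptadec-8-enyl]benzoate F2. KOH as in step 7 would give 2,4-dihydroxy-6-[(8Z,11S)-11-(tert-butyldimethylsilyloxy)heptadec-8-enyl]benzoic acid F3. Heating F3 in DMF rejoins the route at 18.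

Step 4. The reduction may run past the aldehyde stage, or the homologation may be sluggish in the aluminium-laden medium.

The fallback sets out from 6 and comes back at 11. Compound 6 would be reduced fully with LiAlH4 (Et2O, 0 °C) to (9Z,12S)-12-(tert-butyldimethylsilyloxy)octadec-9-en-1-ol F4. F4 would be oxidised with Dess–Martin periodinane (NaHCO3, CH2Cl2) to 8, now isolated. Corey–Fuchs olefination (CBr4, PPh3, CH2Cl2, 0 °C) would then give (10Z,13S)-1,1-dibromo-13-(tert-butyldimethylsilyloxy)nonadeca-1,10-diene F5. Two equivalents of n-BuLi (THF, −78 °C) would convert F5 into 11 by bromine–lithium exchange, rearrangement and deprotonation. Compound 11 is then quenched with 10 as in step 5.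

Step 1. The activated homoallylic alcohol may undergo E2 elimination, and inversion may be partly lost through attack at an acyloxyphosphonium species.

The fallback sets out from 1 and comes back at 4. It separates activation from displacement. MsCl and Et3N (CH2Cl2, 0 °C) would give methyl (9Z,12R)-12-(methylsulfonyloxy)octadec-9-enoate F6. CsOAc with 18-crown-6 in toluene at 80 °C would displace the sulfonate by SN2 with inversion to give methyl (9Z,12S)-12-acetoxyoctadec-9-enoate F7. K2CO3 in MeOH would then release 4.

Further compounds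
F1 | step 6 | methyl 2-[(8Z,11S)-11-(tert-butyldimethylsilyloxy)heptadec-8-enyl]-6-methoxy-4,6-bis(trimethylsilyloxy)cyclohexa-1,4-diene-1-carboxylate (both configurations at ring C6) | CCCCCC[C@H](O[Si](C)(C)C(C)(C)C)C/C=C\CCCCCCCC1=C(C(=O)OC)C(OC)(O[Si](C)(C)C)C=C(O[Si](C)(C)C)C1
F2 | step 6 | methyl 2,4-dihydroxy-6-[(8Z,11S)-11-(tert-butyldimethylsilyloxy)heptadec-8-enyl]benzoate | CCCCCC[C@H](O[Si](C)(C)C(C)(C)C)C/C=C\CCCCCCCc1cc(O)cc(O)c1C(=O)OC
F3 | step 6 | 2,4-dihydroxy-6-[(8Z,11S)-11-(tert-butyldimethylsilyloxy)heptadec-8-enyl]benzoic acid | CCCCCC[C@H](O[Si](C)(C)C(C)(C)C)C/C=C\CCCCCCCc1cc(O)cc(O)c1C(=O)O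
F4 | step 4 | (9Z,12S)-12-(tert-butyldimethylsilyloxy)octadec-9-en-1-ol | CCCCCC[C@H](O[Si](C)(C)C(C)(C)C)C/C=C\CCCCCCCCO
F5 | step 4 | (10Z,13S)-1,1-dibromo-13-(tert-butyldimethylsilyloxy)nonadeca-1,10-diene | CCCCCC[C@H](O[Si](C)(C)C(C)(C)C)C/C=C\CCCCCCCC=C(Br)Br
F6 | step 1 | methyl (9Z,12R)-12-(methylsulfonyloxy)octadec-9-enoate | CCCCCC[C@@H](OS(C)(=O)=O)C/C=C\CCCCCCCC(=O)OC
F7 | step 1 | methyl (9Z,12S)-12-acetoxyoctadec-9-enoate | CCCCCC[C@H](OC(C)=O)C/C=C\CCCCCCCC(=O)OC
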